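**Strategy.** Both ends of the C50 skeleton contain the same irregular lavandulyl unit: ring atoms C1(Me2)–C2(H)–C3 with the C5 side chain, and chain atoms C1'(OH)Me2–C2'(H)(prenyl)–C3'. (R)-Lavandulol therefore supplies C2 and C2' directly. The route rests on closing the only ring, the ε-ring, at C1–C6 by a proton-initiated cation–olefin cyclization of an acyclic pseudoionone analogue that carries the isopropenyl group at C1, an (E)-C5=C6 dienone and an acetate-deactivated side chain. In one operation it forms the six-membered ring, places C4=C5 and sets C6 cis to C2 (1,3 across C1). Two C20 phosphonium salts and a C10 dialdehyde then assemble the polyene by Wittig reactions at C11=C12 and C11'=C12'.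

Key step: step 9

Remark: carotenoid numbering is used in the text (ring C1–C6, chain C7–C15, primed atoms for the acyclic half); (R)-lavandulol, the E-configured C5 phosphonate and the all-E C10 dialdehyde are assumed to be purchasable in the stated stereochemical purity.

Step 1
Reactants: 1 (R)-lavandulol
Product: 2 (R)-lavandulyl iodide, (3R)-3-(iodomethyl)-2,6-dimethylhepta-1,5-diene
Conditions: I2, PPh3, imidazole, CH2Cl2, 0 °C to rt, dark
Reagents that add atoms: iodine, I-I
Why: Appel iodination replaces the primary hydroxyl by SN2 attack of iodide on the oxyphosphonium group at CH2, so the neighbouring stereocentre and both alkenes are untouched under these non-acidic conditions.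

Step 2
Reactants: 2 (R)-lavandulyl iodide; 3 methyl acetoacetate
Product: 4 methyl (6R)-9-methyl-3-oxo-6-(prop-1-en-2-yl)dec-8-enoate
Conditions: 3, NaH, THF, 0 °C; n-BuLi, 0 °C; then 2, 0 °C to rt; aq. NH4Cl
Reagents that add atoms: none
Why: γ-Alkylation of the acetoacetate dianion, whose terminal carbanion is far more nucleophilic than the stabilised central one, with the primary iodide forms C3–C4 by SN2 at a non-stereogenic carbon; a small excess of dianion at 0 °C is planned because the iodide is β-branched.

Step 3
Reactants: 4 methyl (6R)-9-methyl-3-oxo-6-(prop-1-en-2-yl)dec-8-enoate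
Product: 5 methyl (2Z,6R)-3-[(diethoxyphosphoryl)oxy]-9-methyl-6-(prop-1-en-2-yl)deca-2,8-dienoate
Conditions: NaH, Et2O, 0 °C; then ClP(O)(OEt)2, 0 °C
Reagents that add atoms: diethyl chlorophosphate, CCOP(=O)(Cl)OCC
Why: O-Phosphorylation of the chelated sodium enolate of the β-keto ester in ether should give the Z-enol phosphate (ester and phosphate cis), which fixes the later C5=C6 geometry.

Step 4
Reactants: 5 Z-enol phosphate
Product: 6 methyl (2E,6R)-3,9-dimethyl-6-(prop-1-en-2-yl)deca-2,8-dienoate
Conditions: Me2CuLi (from MeLi and CuI), Et2O, -78 to -45 °C; aq. NH4Cl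
Reagents that add atoms: lithium dimethylcuprate, [Li+].C[Cu-]C
Why: Cuprate addition–elimination on the β-phosphoryloxy enoate replaces the phosphate by methyl with retention of alkene geometry, delivering the C5 methyl and the E-trisubstituted enoate.

Step 5
Reactants: 6 E-enoate
Product: 7 (2E,6R)-3,9-dimethyl-6-(prop-1-en-2-yl)deca-2,8-dien-1-ol
Conditions: i-Bu2AlH (2.2 equiv), CH2Cl2, -78 °C; Rochelle salt work-up
Reagents that add atoms: none
Why: Hydride reduction of the conjugated ester by two 1,2-additions gives the allylic alcohol without touching the isolated alkenes or the alkene geometry.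

Step 6
Reactants: 7 allylic alcohol
Product: 9 (3E,5E,9R)-6,12-dimethyl-9-(prop-1-en-2-yl)trideca-3,5,11-trien-2-one, via dienal 8 (not isolated)
Conditions: MnO2 (excess), Ph3P=CHC(O)CH3, toluene, 80 °C
Reagents that add atoms: 1-(triphenylphosphoranylidene)propan-2-one, CC(=O)C=P(c1ccccc1)(c1ccccc1)c1ccccc1
Why: In this tandem oxidation–Wittig olefination MnO2 oxidises only the allylic alcohol to enal 8, which is trapped in the same flask by the stabilised acetonylidene ylide to give the E-enone (C7=C8, bringing C8, C9 and the C9 methyl) without isolating the isomerisation-prone enal.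

Step 7
Reactants: 9 dienone
Product: 10 (3E,5E,9R,11E)-13-hydroxy-6,12-dimethyl-9-(prop-1-en-2-yl)trideca-3,5,11-trien-2-one
Conditions: SeO2 (0.3 equiv), t-BuOOH (2 equiv), CH2Cl2, 0 °C to rt, stopped at partial conversion, 9 recycled
Reagents that add atoms: selenium dioxide, O=[Se]=O; tert-butyl hydroperoxide, CC(C)(C)OO
Why: SeO2-catalysed allylic oxidation (ene reaction followed by 2,3-sigmatropic shift) attacks the most electron-rich alkene, the trisubstituted prenyl group, at its E-methyl and gives the E-allylic alcohol, whereas the dienone alkenes are deactivated and the 1,1-disubstituted alkene reacts more slowly.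

Step 8
Reactants: 10 allylic alcohol
Product: 11 (2E,5R,8E,10E)-2,8-dimethyl-12-oxo-5-(prop-1-en-2-yl)trideca-2,8,10-trien-1-yl acetate
Conditions: Ac2O, pyridine, DMAP (cat.), CH2Cl2, 0 °C
Reagents that add atoms: acetic anhydride, CC(=O)OC(C)=O
Why: Standard acylation of the primary alcohol installs the electron-withdrawing acetate that lowers the basicity and nucleophilicity of the side-chain alkene for the cyclization.

Step 9
Reactants: 11 cyclization precursor (acetate)
Product: 12 (3E)-4-{(1R,5R)-5-[(2E)-4-acetoxy-3-methylbut-2-en-1-yl]-2,6,6-trimethylcyclohex-2-en-1-yl}but-3-en-2-one, the (2R,6R)-2-substituted α-ionone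
Conditions: ClSO3H (3 equiv), 2-nitropropane, -78 °C, 10–20 min; poured into cold aq. NaHCO3
Reagents that add atoms: none
Why: ClSO3H protonates the ketone and acetate oxygens, which switches off the alkenes next to them, and then the CH2 terminus of the only unencumbered alkene, the isopropenyl group, so that the tertiary C1 cation is captured by C6 of the (E)-C5=C6 alkene and the resulting tertiary C5 cation loses H-4 to give the C4=C5 alkene. The closest known reaction type is the Brønsted-acid cation–olefin cyclization of pseudoionones and pseudoirones to α-ionones and α-irones. The ε-ring is closed through the C1–C6 bond in a 6-endo mode (both alkene carbons become ring atoms) via a chair-like transition state. The new stereocentre C6 is controlled by the C2 centre inherited from lavandulol: the C2 side chain lies equatorial, anti to the forming bond and clear of the two C1 methyls, while the E geometry of C5=C6 places C7 equatorial, so that C6 is formed cis to C2 (2R,6R). The step needs initiation at the isopropenyl group only, cis closure, an untouched C2 centre and kinetic loss of H-4, which are secured by the acetate-deactivated side-chain alkene (it could in any case only close a four-membered ring or an anti-Markovnikov five-membered ring), by the geometrically defined enone from step 4, and by a strong acid at -78 °C with a cold basic quench so that ring closure outruns loss of H-2 or a 1,2-hydride shift and the ring alkene is not drawn into conjugation with erasure of C6. That the C2 configuration survives next to the cation is a rate argument and should be checked on the first run by chiral chromatography against material made from racemic lavandulol.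

Step 10
Reactants: 12 ring ketone acetate
Product: 13 (1E)-1-{(1R,5R)-5-[(2E)-4-hydroxy-3-methylbut-2-en-1-yl]-2,6,6-trimethylcyclohex-2-en-1-yl}-3-methylpenta-1,4-dien-3-ol (both epimers at the new carbinol carbon C9)
Conditions: CH2=CHMgBr (4 equiv), THF, -78 to 0 °C; aq. NH4Cl
Reagents that add atoms: vinylmagnesium bromide, C=C[Mg]Br
Why: Grignard 1,2-addition to the methyl enone, as practised on ionones, brings C10 and C11 while the excess reagent removes the acetate by double addition; the new carbinol centre forms unselectively, which is irrelevant because it is ionised in step 11.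

Step 11
Reactants: 13 vinyl carbinol diol
Product: 14 [(2E,4E)-5-{(1R,5R)-5-[(2E)-4-hydroxy-3-methylbut-2-en-1-yl]-2,6,6-trimethylcyclohex-2-en-1-yl}-3-methylpenta-2,4-dien-1-yl]triphenylphosphonium bromide (ring C20 salt)
Conditions: PPh3·HBr (1.0 equiv), MeOH, 0 °C to rt; trituration with EtOAc/Et2O
Reagents that add atoms: triphenylphosphine hydrobromide, [Br-].[PH+](c1ccccc1)(c1ccccc1)c1ccccc1
Why: The tertiary, doubly allylic carbinol ionises to a pentadienyl cation that the phosphine traps at the unhindered terminus C11 (allylic transposition, thermodynamic 9E geometry), whereas the isolated primary allylic alcohol of the side chain ionises far more slowly at this temperature.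

Step 12
Reactants: 14 ring C20 salt; 15 (2E,4E,6E)-2,7-dimethylocta-2,4,6-trienedial
Product: 17 all-E (2R,6R)-2-[(2E)-4-hydroxy-3-methylbut-2-enyl]-12'-apo-ε-caroten-12'-al (C30 aldehyde), via 11Z isomer 16 (not isolated)
Conditions: 15 (3 equiv), NaOMe, MeOH/CH2Cl2, 0 °C to rt; aqueous work-up; I2 (cat.), CH2Cl2, rt, diffuse light
Reagents that add atoms: none
Why: Wittig olefination of the allylic ylide with one formyl group of the dialdehyde, which is used in excess to suppress double olefination, forms C11=C12 as an E/Z mixture, and iodine-catalysed equilibration converts the hindered 11Z isomer 16 into the all-E aldehyde.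

Step 13
Reactants: 1 (R)-lavandulol
Product: 18 (2S)-2-(2-hydroxypropan-2-yl)-5-methylhex-4-en-1-ol
Conditions: Co(acac)2 (cat.), PhSiH3, O2 (1 atm), i-PrOH, rt; aq. Na2S2O3
Reagents that add atoms: dioxygen, O=O
Why: Mukaiyama hydration (hydrogen-atom transfer from a cobalt hydride, then oxygen capture of the tertiary radical) is Markovnikov-selective and considerably faster for the unhindered 1,1-disubstituted alkene than for the trisubstituted prenyl alkene, and it leaves the stereocentre untouched (the descriptor changes only through the priority rules).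

Step 14
Reactants: 18 diol
Product: 19 bis(triethylsilyl) ether of 18
Conditions: Et3SiOTf (2.5 equiv), 2,6-lutidine, CH2Cl2, -78 to 0 °C
Reagents that add atoms: triethylsilyl trifluoromethanesulfonate, CC[Si](CC)(CC)OS(=O)(=O)C(F)(F)F
Why: A silyl triflate with a hindered base silylates both the primary and the hindered tertiary hydroxyl, the latter needing protection to prevent retro-aldol cleavage at the aldehyde stage.

Step 15
Reactants: 19 bis(triethylsilyl) ether
Product: 20 (2R)-5-methyl-2-[2-(triethylsilyloxy)propan-2-yl]hex-4-enal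
Conditions: (COCl)2, DMSO, CH2Cl2, -78 to -30 °C; then Et3N, -78 to 0 °C
Reagents that add atoms: none
Why: Under Swern conditions a primary triethylsilyl ether is cleaved by the activated sulfonium species and oxidised directly to the aldehyde while the tertiary silyl ether is inert, and the amine base at low temperature should not epimerise the α-stereocentre.

Step 16
Reactants: 20 aldehyde; 21 triethyl (E)-3-methyl-4-phosphonocrotonate
Product: 22 ethyl (2E,4E,6S)-3,9-dimethyl-6-[2-(triethylsilyloxy)propan-2-yl]deca-2,4,8-trienoate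
Conditions: 21, LiN(SiMe3)2, THF, -78 °C; then 20, -78 to 0 °C
Reagents that add atoms: none
Why: Horner–Wadsworth–Emmons olefination with the lithiated vinylogous phosphonate forms the E-configured C3'=C4' alkene, addition at -78 °C being faster than enolisation or β-elimination of the β-silyloxy aldehyde, and any minor 5'Z isomer is removed by chromatography.

Step 17
Reactants: 22 dienoate
Product: 23 (2E,4E,6S)-3,9-dimethyl-6-[2-(triethylsilyloxy)propan-2-yl]deca-2,4,8-trien-1-ol
Conditions: i-Bu2AlH (2.2 equiv), CH2Cl2, -78 °C; Rochelle salt work-up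
Reagents that add atoms: none
Why: Hydride reduction of the conjugated ester gives the allylic alcohol, and the tertiary silyl ether and the alkenes are inert to the reagent.

Step 18
Reactants: 23 dienol
Product: 24 (2E,4E,6S)-3,9-dimethyl-6-[2-(triethylsilyloxy)propan-2-yl]deca-2,4,8-trienal
Conditions: MnO2 (excess), CH2Cl2, rt
Reagents that add atoms: none
Why: MnO2 oxidises allylic alcohols selectively to the conjugated aldehyde without over-oxidation or alkene isomerisation.

Step 19
Reactants: 24 dienal; 21 triethyl (E)-3-methyl-4-phosphonocrotonate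
Product: 25 ethyl (2E,4E,6E,8E,10S)-3,7,13-trimethyl-10-[2-(triethylsilyloxy)propan-2-yl]tetradeca-2,4,6,8,12-pentaenoate (C20 ester)
Conditions: 21, LiN(SiMe3)2, THF, -78 °C; then 24, -78 to 0 °C
Reagents that add atoms: none
Why: A second Horner–Wadsworth–Emmons olefination with the same C5 phosphonate forms the E-configured C7'=C8' alkene on a non-enolisable conjugated aldehyde, any minor 9'Z isomer being removed by chromatography.

Step 20
Reactants: 25 C20 ester
Product: 26 (2E,4E,6E,8E,10S)-3,7,13-trimethyl-10-[2-(triethylsilyloxy)propan-2-yl]tetradeca-2,4,6,8,12-pentaen-1-ol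
Conditions: i-Bu2AlH (2.2 equiv), CH2Cl2, -78 °C; Rochelle salt work-up
Reagents that add atoms: none
Why: Hydride reduction of the polyenoate by 1,2-addition gives the primary polyenylic alcohol without affecting the silyl ether.

Step 21
Reactants: 26 C20 alcohol
Product: 27 [(2E,4E,6E,8E,10S)-10-(2-hydroxypropan-2-yl)-3,7,13-trimethyltetradeca-2,4,6,8,12-pentaen-1-yl]triphenylphosphonium bromide (acyclic C20 salt)
Conditions: PPh3·HBr (1.3 equiv), MeOH, rt, dark
Reagents that add atoms: triphenylphosphine hydrobromide, [Br-].[PH+](c1ccccc1)(c1ccccc1)c1ccccc1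
Why: The polyenylic primary alcohol ionises readily and the phosphine adds at the terminal C11' to give the E-allylic salt, while the methanolic acid solvolyses the tertiary triethylsilyl ether in the same operation.

Step 22
Reactants: 17 C30 aldehyde; 27 acyclic C20 salt
Product: 29 target, all-E (2R,6R,2'S)-2-[(2E)-4-hydroxy-3-methylbut-2-enyl]-2'-(3-methylbut-2-enyl)-3',4'-didehydro-1',2'-dihydro-ε,ψ-caroten-1'-ol, via 11'Z isomer 28 (not isolated)
Conditions: NaOMe, MeOH/CH2Cl2, rt, Ar, dark; aqueous work-up; then reflux in n-heptane, Ar, dark; crystallisation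
Reagents that add atoms: none
Why: Wittig olefination of the C20 ylide with the C30 aldehyde forms C11'=C12' as an E/Z mixture and heating converts the strained 11'Z isomer 28 into the all-E polyene, the free hydroxyl groups being tolerated under methoxide and no stereocentre being touched.

**Compound list**

1 | (R)-lavandulol, (2R)-5-methyl-2-(prop-1-en-2-yl)hex-4-en-1-ol | CC(C)=CC[C@@H](CO)C(C)=C | starting material
2 | (R)-lavandulyl iodide, (3R)-3-(iodomethyl)-2,6-dimethylhepta-1,5-diene | IC[C@H](CC=C(C)C)C(C)=C | intermediate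
3 | methyl acetoacetate | COC(=O)CC(C)=O | starting material
4 | methyl (6R)-9-methyl-3-oxo-6-(prop-1-en-2-yl)dec-8-enoate | COC(=O)CC(=O)CC[C@H](CC=C(C)C)C(C)=C | intermediate
5 | methyl (2Z,6R)-3-[(diethoxyphosphoryl)oxy]-9-methyl-6-(prop-1-en-2-yl)deca-2,8-dienoate | COC(=O)/C=C(\OP(=O)(OCC)OCC)CC[C@H](CC=C(C)C)C(C)=C | intermediate
6 | methyl (2E,6R)-3,9-dimethyl-6-(prop-1-en-2-yl)deca-2,8-dienoate | COC(=O)/C=C(\C)CC[C@H](CC=C(C)C)C(C)=C | intermediate
7 | (2E,6R)-3,9-dimethyl-6-(prop-1-en-2-yl)deca-2,8-dien-1-ol | OC/C=C(\C)CC[C@H](CC=C(C)C)C(C)=C | intermediate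
8 | (2E,6R)-3,9-dimethyl-6-(prop-1-en-2-yl)deca-2,8-dienal (not isolated) | O=C/C=C(\C)CC[C@H](CC=C(C)C)C(C)=C | intermediate
9 | (3E,5E,9R)-6,12-dimethyl-9-(prop-1-en-2-yl)trideca-3,5,11-trien-2-one | CC(=O)/C=C/C=C(\C)CC[C@H](CC=C(C)C)C(C)=C | intermediate
10 | (3E,5E,9R,11E)-13-hydroxy-6,12-dimethyl-9-(prop-1-en-2-yl)trideca-3,5,11-trien-2-one | CC(=O)/C=C/C=C(\C)CC[C@H](C/C=C(\C)CO)C(C)=C | intermediate
11 | (2E,5R,8E,10E)-2,8-dimethyl-12-oxo-5-(prop-1-en-2-yl)trideca-2,8,10-trien-1-yl acetate | CC(=O)/C=C/C=C(\C)CC[C@H](C/C=C(\C)COC(C)=O)C(C)=C | intermediate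
12 | (3E)-4-{(1R,5R)-5-[(2E)-4-acetoxy-3-methylbut-2-en-1-yl]-2,6,6-trimethylcyclohex-2-en-1-yl}but-3-en-2-one | CC(=O)/C=C/[C@@H]1C(C)=CC[C@H](C/C=C(\C)COC(C)=O)C1(C)C | intermediate
13 | (1E)-1-{(1R,5R)-5-[(2E)-4-hydroxy-3-methylbut-2-en-1-yl]-2,6,6-trimethylcyclohex-2-en-1-yl}-3-methylpenta-1,4-dien-3-ol, carbinol epimers | C=CC(C)(O)/C=C/[C@@H]1C(C)=CC[C@H](C/C=C(\C)CO)C1(C)C | intermediate
14 | [(2E,4E)-5-{(1R,5R)-5-[(2E)-4-hydroxy-3-methylbut-2-en-1-yl]-2,6,6-trimethylcyclohex-2-en-1-yl}-3-methylpenta-2,4-dien-1-yl]triphenylphosphonium bromide | C(/C=C(C)/C=C/[C@@H]1C(C)=CC[C@H](C/C=C(\C)CO)C1(C)C)[P+](c1ccccc1)(c1ccccc1)c1ccccc1.[Br-] | intermediate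
15 | (2E,4E,6E)-2,7-dimethylocta-2,4,6-trienedial | O=C/C(C)=C/C=C/C=C(C)/C=O | starting material
16 | 11Z isomer of the C30 aldehyde 17 (not isolated) | O=C/C(C)=C/C=C/C=C(C)/C=C\C=C(C)\C=C\[C@@H]1C(C)=CC[C@H](C/C=C(\C)CO)C1(C)C | intermediate
17 | all-E (2R,6R)-2-[(2E)-4-hydroxy-3-methylbut-2-enyl]-12'-apo-ε-caroten-12'-al | O=C/C(C)=C/C=C/C=C(C)/C=C/C=C(C)/C=C/[C@@H]1C(C)=CC[C@H](C/C=C(\C)CO)C1(C)C | intermediate
18 | (2S)-2-(2-hydroxypropan-2-yl)-5-methylhex-4-en-1-ol | CC(C)=CC[C@@H](CO)C(C)(C)O | intermediate
19 | (2S)-bis(triethylsilyl) ether of 18 | CC(C)=CC[C@@H](CO[Si](CC)(CC)CC)C(C)(C)O[Si](CC)(CC)CC | intermediate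
20 | (2R)-5-methyl-2-[2-(triethylsilyloxy)propan-2-yl]hex-4-enal | CC(C)=CC[C@@H](C=O)C(C)(C)O[Si](CC)(CC)CC | intermediate
21 | triethyl (E)-3-methyl-4-phosphonocrotonate, ethyl (2E)-4-(diethoxyphosphoryl)-3-methylbut-2-enoate | CCOC(=O)/C=C(\C)CP(=O)(OCC)OCC | starting material
22 | ethyl (2E,4E,6S)-3,9-dimethyl-6-[2-(triethylsilyloxy)propan-2-yl]deca-2,4,8-trienoate | CC(C)=CC[C@@H](/C=C/C(C)=C/C(=O)OCC)C(C)(C)O[Si](CC)(CC)CC | intermediate
23 | (2E,4E,6S)-3,9-dimethyl-6-[2-(triethylsilyloxy)propan-2-yl]deca-2,4,8-trien-1-ol | CC(C)=CC[C@@H](/C=C/C(C)=C/CO)C(C)(C)O[Si](CC)(CC)CC | intermediate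
24 | (2E,4E,6S)-3,9-dimethyl-6-[2-(triethylsilyloxy)propan-2-yl]deca-2,4,8-trienal | CC(C)=CC[C@@H](/C=C/C(C)=C/C=O)C(C)(C)O[Si](CC)(CC)CC | intermediate
25 | ethyl (2E,4E,6E,8E,10S)-3,7,13-trimethyl-10-[2-(triethylsilyloxy)propan-2-yl]tetradeca-2,4,6,8,12-pentaenoate | CC(C)=CC[C@@H](/C=C/C(C)=C/C=C/C(C)=C/C(=O)OCC)C(C)(C)O[Si](CC)(CC)CC | intermediate
26 | (2E,4E,6E,8E,10S)-3,7,13-trimethyl-10-[2-(triethylsilyloxy)propan-2-yl]tetradeca-2,4,6,8,12-pentaen-1-ol | CC(C)=CC[C@@H](/C=C/C(C)=C/C=C/C(C)=C/CO)C(C)(C)O[Si](CC)(CC)CC | intermediate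
27 | [(2E,4E,6E,8E,10S)-10-(2-hydroxypropan-2-yl)-3,7,13-trimethyltetradeca-2,4,6,8,12-pentaen-1-yl]triphenylphosphonium bromide | CC(C)=CC[C@@H](/C=C/C(C)=C/C=C/C(C)=C/C[P+](c1ccccc1)(c1ccccc1)c1ccccc1)C(C)(C)O.[Br-] | intermediate
28 | 11'Z isomer of the target (not isolated) | CC(C)=CC[C@@H](/C=C/C(C)=C/C=C/C(C)=C/C=C\C(C)=C\C=C\C=C(C)\C=C\C=C(C)\C=C\[C@@H]1C(C)=CC[C@H](C/C=C(\C)CO)C1(C)C)C(C)(C)O | intermediate
29 | CNP0409952.1, all-E (2R,6R,2'S)-2-[(2E)-4-hydroxy-3-methylbut-2-enyl]-2'-(3-methylbut-2-enyl)-3',4'-didehydro-1',2'-dihydro-ε,ψ-caroten-1'-ol | CC(C)=CC[C@@H](/C=C/C(C)=C/C=C/C(C)=C/C=C/C(C)=C/C=C/C=C(C)/C=C/C=C(C)/C=C/[C@@H]1C(C)=CC[C@H](C/C=C(\C)CO)C1(C)C)C(C)(C)O | target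

**Totals**

Total step count: 22 steps.
Longest linear sequence: 13 steps (steps 1 to 12, then step 22), starting from (R)-lavandulol.

**Steps most likely to fail**

Step 9 (key cyclization). The open C1 cation may lose H-2 or undergo a 1,2-hydride shift before the ring closes, which would erode the configuration at C2. The 2,6-cis preference may also be eroded, or the new ring alkene may migrate into conjugation and erase C6. The fallback sets out from 11 and replaces the proton by a bridged mercury electrophile. Hg(OTf)2 with N,N-dimethylaniline in nitromethane at -20 °C should add to the isopropenyl group as a mercurinium ion, which cannot lose H-2 or shift hydride. The same chair-like C1–C6 closure, loss of H-4 and work-up with aqueous NaCl should then give the C1-(chloromercurio)methyl ketone F1. Reductive demercuration with NaBH4 in aqueous NaOH/THF, run cold, concentrated and briefly so that hydrogen transfer outruns radical 5-exo closure and enone reduction, turns the CH2HgCl group into the second C1 methyl. The route is rejoined at 12.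

Step 7 (allylic oxidation). Oxidation may also take place at the isopropenyl group, at its methyl or at the C2 methine, the latter destroying the stereocentre, and the alcohol may be over-oxidised. The fallback sets out from 9 and builds the oxidised side chain by cleavage and olefination instead. mCPBA (1 equiv, CH2Cl2, NaHCO3, -20 °C) should epoxidise the more electron-rich trisubstituted alkene to the epoxide F2. HIO4 in THF/H2O cleaves it, with loss of acetone, to the aldehyde F3. Wittig reaction with 2-(triphenylphosphoranylidene)propanal gives the (E)-enal F4. NaBH4 in EtOH/CH2Cl2 at -78 °C reduces the aldehyde in preference to the dienone ketone. The route is rejoined at 10.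

Step 11 (phosphonium salt formation). The primary allylic alcohol of the side chain may ionise alongside the tertiary carbinol, leading to double phosphonium formation or solvolysis at the side chain. The fallback sets out from 13 and masks that hydroxyl first. Ac2O in pyridine at 0 °C acetylates only the primary alcohol, giving the monoacetate F5. PPh3·HBr then meets a single ionisable alcohol and gives the acetoxy phosphonium bromide F6. Wittig reaction with 15 as in step 12 gives the acetoxy C30 aldehyde F7 together with its 11Z isomer F8. K2CO3 in MeOH removes the acetate to give 17 and 16, which are equilibrated with iodine as in step 12. The route is rejoined at 17.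

**Further compounds**

F1 | step 9 | C1-(chloromercurio)methyl analogue of 12 (C1 epimers) | CC(=O)/C=C/[C@@H]1C(C)=CC[C@H](C/C=C(\C)COC(C)=O)C1(C)C[Hg]Cl
F2 | step 7 | 11,12-epoxide of 9 (epoxide epimers) | CC(=O)/C=C/C=C(\C)CC[C@H](CC1OC1(C)C)C(C)=C
F3 | step 7 | (3R,6E,8E)-6-methyl-10-oxo-3-(prop-1-en-2-yl)undeca-6,8-dienal | CC(=O)/C=C/C=C(\C)CC[C@H](CC=O)C(C)=C
F4 | step 7 | (2E,5R,8E,10E)-2,8-dimethyl-12-oxo-5-(prop-1-en-2-yl)trideca-2,8,10-trienal | CC(=O)/C=C/C=C(\C)CC[C@H](C/C=C(\C)C=O)C(C)=C
F5 | step 11 | primary monoacetate of 13 | C=CC(C)(O)/C=C/[C@@H]1C(C)=CC[C@H](C/C=C(\C)COC(C)=O)C1(C)C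
F6 | step 11 | side-chain acetate of phosphonium bromide 14 | C(/C=C(C)/C=C/[C@@H]1C(C)=CC[C@H](C/C=C(\C)COC(C)=O)C1(C)C)[P+](c1ccccc1)(c1ccccc1)c1ccccc1.[Br-]
F7 | step 11 | side-chain acetate of the all-E C30 aldehyde 17 | O=C/C(C)=C/C=C/C=C(C)/C=C/C=C(C)/C=C/[C@@H]1C(C)=CC[C@H](C/C=C(\C)COC(C)=O)C1(C)C
F8 | step 11 | side-chain acetate of the 11Z C30 aldehyde 16 | O=C/C(C)=C/C=C/C=C(C)/C=C\C=C(C)\C=C\[C@@H]1C(C)=CC[C@H](C/C=C(\C)COC(C)=O)C1(C)C
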